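**Retrosynthetic overview**

1. Target 15 ⇐ 8α-acetoxy-13,18-diol 13 (both primary carbons oxidised at the end) ⇐ triacetate 12 ⇐ triol 11 ⇐ reduction of the 18-acetoxy δ-lactone 10. The C8 acetate is put on while C13 is an alcohol, because an 8-hydroxy-13-acid closes back to the lactone on acylation.
2. Lactone 10 ⇐ acyclic all-(E) 14-acetoxy-farnesylacetic acid 9 by one enzymatic proton-initiated cyclisation that forms C4–C5, C9–C10 and C8–O: ring A first, ring B second, the δ-lactone last.
3. The feature the plan rests on: rings A and B are a trans-decalin with an unsubstituted CH2 at C3, the five stereocentres C4, C5, C10, C9 and C8 lie on one head-to-tail isoprenoid chain, and O8 stands 1,5 to the C13 carboxyl. The core is therefore the chair–chair fold of a C18-oxygenated (E,E,E)-triene acid.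
4. Acid 9 ⇐ (E,E)-farnesyl bromide 1 + diethyl malonate 2, then SeO2 oxidation of the terminal (E)-methyl, saponification and O-acetylation. The 4E alkene is bought with 1; a Claisen rearrangement of a tertiary allylic alcohol would give a 4E/4Z mixture.

Key step: step 6

Remark on the chemistry: labdane numbering is used for the bicyclic compounds (C13 = side-chain carboxyl carbon, C17 = methyl on C8, C18 = 4α carbon, C19 = 4β methyl, C20 = methyl on C10); chain carbons C13, C12, C9, C8, C5, C4 and C1 of the acyclic acid become C4, C3, C10, C5, C8, C9 and C13; the target SMILES is read as (4R,5R,8R,9R,10S), that is 4α-carboxyl, 5α-H, 8α-acetoxy, 9α-H, 10β-methyl.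

**Route**

Step 1
Reactants: 1 (2E,6E)-farnesyl bromide; 2 diethyl malonate
Product: 4 diethyl 2-[(2E,6E)-3,7,11-trimethyldodeca-2,6,10-trien-1-yl]propanedioate, via sodium diethyl malonate 3 (not isolated)
Conditions: NaH, 2 (2.5 equiv), THF, 0 °C; then 1, 0 °C to rt
Reagents that add atoms: none
Why: Malonic ester alkylation, in which the soft sodium enolate displaces the primary allylic bromide by SN2 so that both alkene geometries of 1 are carried over unchanged, with excess 2 holding back dialkylation.

Step 2
Reactants: 4 diethyl farnesylmalonate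
Product: 5 ethyl (4E,8E)-5,9,13-trimethyltetradeca-4,8,12-trienoate
Conditions: LiCl (2 equiv), H2O (2 equiv), DMSO, 150 °C
Reagents that add atoms: none
Why: Krapcho dealkoxycarbonylation (chloride dealkylates one ester, the carboxylate loses CO2, the enolate is protonated) under neutral conditions that leave the three trisubstituted alkenes untouched.

Step 3
Reactants: 5 ethyl farnesylacetate
Product: 6 ethyl (4E,8E,12E)-14-hydroxy-5,9,13-trimethyltetradeca-4,8,12-trienoate
Conditions: SeO2 (0.1 equiv), t-BuOOH (70% aq.), salicylic acid (cat.), CH2Cl2, 0 °C to rt, stopped at partial conversion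
Reagents that add atoms: tert-butyl hydroperoxide CC(C)(C)OO; selenium dioxide O=[Se]=O
Why: Sharpless–Umbreit allylic oxidation (ene reaction, then [2,3]-sigmatropic shift), which should prefer the terminal isopropylidene group as the most electron-rich and least hindered alkene and gives the (E)-allylic alcohol through the shift.

Step 4
Reactants: 6 ethyl 14-hydroxy ester
Product: 7 (4E,8E,12E)-14-hydroxy-5,9,13-trimethyltetradeca-4,8,12-trienoic acid
Conditions: LiOH·H2O, THF/H2O, rt; then dilute aq. HCl to pH 3, 0 °C
Reagents that add atoms: lithium hydroxide [Li+].[OH-]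
Why: Ester saponification followed by cold acidification, to which the allylic alcohol and the alkenes are inert.

Step 5
Reactants: 7 hydroxy acid
Product: 9 (4E,8E,12E)-14-acetoxy-5,9,13-trimethyltetradeca-4,8,12-trienoic acid, via acetic mixed anhydride 8 (not isolated)
Conditions: Ac2O (3 equiv), pyridine, DMAP (cat.), CH2Cl2, 0 °C to rt; then H2O, THF, rt
Reagents that add atoms: acetic anhydride CC(=O)OC(C)=O; water O
Why: DMAP-catalysed O-acetylation of the primary allylic alcohol, in which the carboxyl group is taken to the mixed anhydride 8 and then hydrolysed back by water while the acetate ester stays.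

Step 6
Reactants: 9 14-acetoxy triene acid
Product: 10 (4R,5R,8R,9R,10S)-18-acetoxy-8α,13-epoxy-14,15,16-trinorlabdan-13-one (18-acetoxy bicyclic δ-lactone)
Conditions: squalene–hopene cyclase from Alicyclobacillus acidocaldarius (active-site variant chosen by screening, heat-clarified E. coli lysate), citrate buffer pH 6.0, 2-hydroxypropyl-β-cyclodextrin, 50 °C
Reagents that add atoms: none
Why: Proposed new method: the active-site aspartic acid of the cyclase (Asp376) protonates C3 of the terminal alkene of 9, held in a chair–chair fold, and the charge runs down the chain in one anti-periplanar cascade in which C5 closes on C4 (6-endo, ring A), C9 closes on C10 (6-endo, ring B) and a carboxylate oxygen captures the tertiary C8 cation (six-membered O-closure to the δ-lactone), so that C4–C5, C9–C10 and C8–O form and C3 is left as CH2. The closest known reaction type is the squalene–hopene cyclase bicyclisation–lactonisation of (E,E)-homofarnesic acid to sclareolide, which has not been shown for a substrate whose initiating alkene carries an allylic acetoxy group. C4 is set by the (12E) geometry (acetoxymethyl trans to the chain, hence equatorial 4α, methyl axial 4β), C5 and C10 by anti addition across the (8E) alkene (5α-H, 10β-methyl, trans fusion), and C9 and C8 by anti addition across the (4E) alkene (9α-H, 8β-methyl, 8α-oxygen). The absolute sense is set by the enzyme, which binds one of the two mirror-image folds and delivers the proton to one face of C3. The step needs protonation at the 12,13-alkene only and ring A closure ahead of capture of C4 by water or by the acetate carbonyl: the substrate offers the acid only its chain terminus, its (E) geometry keeps C5 within bonding distance of C4 as the proton arrives, and the carboxylate sits five atoms from C8. The inductive pull of the acetoxy group on the C4 cation is the open point, to be met by screening active-site variants.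

Step 7
Reactants: 10 18-acetoxy δ-lactone
Product: 11 (4R,5R,8R,9R,10S)-14,15,16-trinorlabdane-8α,13,18-triol
Conditions: LiAlH4, THF, 0 °C to reflux; then H2O, aq. NaOH
Reagents that add atoms: none
Why: Hydride reduction of the δ-lactone to the 8,13-diol and of the acetate to the C18 alcohol in one operation without touching a stereocentre, which removes the carboxyl that would otherwise recapture O8 when the tertiary alcohol is acylated.

Step 8
Reactants: 11 triol
Product: 12 (4R,5R,8R,9R,10S)-8α,13,18-triacetoxy-14,15,16-trinorlabdane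
Conditions: AcCl (6 equiv), N,N-dimethylaniline, CH2Cl2, 0 °C to 40 °C
Reagents that add atoms: acetyl chloride CC(Cl)=O
Why: Exhaustive acylation with acetyl chloride and N,N-dimethylaniline, the classical method for tertiary alcohols, in which the two primary hydroxyls react at once and the hindered 8α-hydroxyl more slowly, the weakly acidic anilinium salt being unable to ionise the tertiary centre.

Step 9
Reactants: 12 triacetate
Product: 13 (4R,5R,8R,9R,10S)-8α-acetoxy-14,15,16-trinorlabdane-13,18-diol
Conditions: K2CO3 (0.3 equiv), MeOH, 0 °C to rt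
Reagents that add atoms: none
Why: Base-catalysed transesterification (Zemplén-type methanolysis) should be faster by orders of magnitude at the two primary acetates than at the shielded tertiary 8α-acetate, and the 1,5-distance between O8 and O13 rules out acyl migration.

Step 10
Reactants: 13 8α-acetoxy diol
Product: 14 (4R,5R,8R,9R,10S)-8α-acetoxy-14,15,16-trinorlabdane-13,18-dial
Conditions: Dess–Martin periodinane, CH2Cl2, rt
Reagents that add atoms: none
Why: Dess–Martin oxidation of both primary alcohols to aldehydes under near-neutral conditions; the C18 aldehyde sits on the quaternary C4 and cannot epimerise, and the tertiary acetate is untouched.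

Step 11
Reactants: 14 dialdehyde
Product: 15 (4R,5R,8R,9R,10S)-8α-acetoxy-14,15,16-trinorlabdane-13,18-dioic acid (target)
Conditions: NaClO2, NaH2PO4, 2-methyl-2-butene, t-BuOH/H2O, rt
Reagents that add atoms: sodium chlorite [Na+].[O-]Cl=O
Why: Pinnick oxidation takes both aldehydes to the carboxylic acids at about pH 4 with an alkene scavenger for hypochlorite, conditions under which the tertiary acetate and all five stereocentres are stable.

**Compound list**

1 | (2E,6E)-farnesyl bromide | CC(C)=CCC/C(C)=C/CC/C(C)=C/CBr | starting material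
2 | diethyl malonate | CCOC(=O)CC(=O)OCC | starting material
3 | sodium diethyl malonate (enolate, not isolated) | [Na+].CCOC(=O)[CH-]C(=O)OCC | intermediate
4 | diethyl 2-[(2E,6E)-3,7,11-trimethyldodeca-2,6,10-trien-1-yl]propanedioate | CC(C)=CCC/C(C)=C/CC/C(C)=C/CC(C(=O)OCC)C(=O)OCC | intermediate
5 | ethyl (4E,8E)-5,9,13-trimethyltetradeca-4,8,12-trienoate | CC(C)=CCC/C(C)=C/CC/C(C)=C/CCC(=O)OCC | intermediate
6 | ethyl (4E,8E,12E)-14-hydroxy-5,9,13-trimethyltetradeca-4,8,12-trienoate | OC/C(C)=C/CC/C(C)=C/CC/C(C)=C/CCC(=O)OCC | intermediate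
7 | (4E,8E,12E)-14-hydroxy-5,9,13-trimethyltetradeca-4,8,12-trienoic acid | OC/C(C)=C/CC/C(C)=C/CC/C(C)=C/CCC(=O)O | intermediate
8 | acetic (4E,8E,12E)-14-acetoxy-5,9,13-trimethyltetradeca-4,8,12-trienoic anhydride (not isolated) | CC(=O)OC/C(C)=C/CC/C(C)=C/CC/C(C)=C/CCC(=O)OC(C)=O | intermediate
9 | (4E,8E,12E)-14-acetoxy-5,9,13-trimethyltetradeca-4,8,12-trienoic acid | CC(=O)OC/C(C)=C/CC/C(C)=C/CC/C(C)=C/CCC(=O)O | intermediate
10 | (4R,5R,8R,9R,10S)-18-acetoxy-8α,13-epoxy-14,15,16-trinorlabdan-13-one | O=C3O[C@]1(C)CC[C@@H]2[C@](C)(CCC[C@@]2(C)COC(C)=O)[C@H]1CC3 | intermediate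
11 | (4R,5R,8R,9R,10S)-14,15,16-trinorlabdane-8α,13,18-triol | O[C@]1(C)CC[C@@H]2[C@](C)(CCC[C@@]2(C)CO)[C@H]1CCCO | intermediate
12 | (4R,5R,8R,9R,10S)-8α,13,18-triacetoxy-14,15,16-trinorlabdane | CC(=O)O[C@]1(C)CC[C@@H]2[C@](C)(CCC[C@@]2(C)COC(C)=O)[C@H]1CCCOC(C)=O | intermediate
13 | (4R,5R,8R,9R,10S)-8α-acetoxy-14,15,16-trinorlabdane-13,18-diol | CC(=O)O[C@]1(C)CC[C@@H]2[C@](C)(CCC[C@@]2(C)CO)[C@H]1CCCO | intermediate
14 | (4R,5R,8R,9R,10S)-8α-acetoxy-14,15,16-trinorlabdane-13,18-dial | CC(=O)O[C@]1(C)CC[C@@H]2[C@](C)(CCC[C@@]2(C)C=O)[C@H]1CCC=O | intermediate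
15 | (4R,5R,8R,9R,10S)-8α-acetoxy-14,15,16-trinorlabdane-13,18-dioic acid | CC(=O)O[C@]1(C)CC[C@@H]2[C@](C)(CCC[C@@]2(C)C(=O)O)[C@H]1CCC(=O)O | target

**Step count**

Total steps: 11. Longest linear sequence: 11 steps (1 to 15).

**Steps most likely to fail**

Step 6 (new method). The acetoxy-substituted terminal alkene may not be protonated in the active site, so that no turnover occurs. The developing C4 cation may be intercepted by water or by the acetate carbonyl before ring A closes, or the acetate may be hydrolysed during the incubation. The fallback uses known reactions only; it sets out from 6 and comes back to the route at 11.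
- Sharpless asymmetric epoxidation of the allylic alcohol 6 (Ti(OiPr)4, (+)-diethyl (2R,3R)-tartrate, t-BuOOH, 4 Å molecular sieves, CH2Cl2, −20 °C) should give the (12S,13S)-epoxy alcohol F1, and acetylation (Ac2O, pyridine) the epoxy acetate F2.
- Radical epoxypolyene bicyclisation with Cp2TiCl (trivalent titanium, made in the flask from Cp2TiCl2 and Mn dust, THF, rt) opens the epoxide homolytically at the tertiary carbon and runs two 6-endo closures that end in the exocyclic alkene. It should give ethyl 18-acetoxy-3β-hydroxy-14,15,16-trinorlabd-8(17)-en-13-oate F3, with the epoxide configuration setting the absolute sense and the acetoxymethyl group expected equatorial.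
- The C3 hydroxyl is then removed by Barton–McCombie deoxygenation through the O-phenyl thionocarbonate F4 (PhOC(S)Cl, pyridine, DMAP; then Bu3SnH, AIBN, toluene, 100 °C) to the 3-deoxy alkene ester F5.
- Epoxidation from the α face, away from the axial C10 methyl (mCPBA, NaHCO3, CH2Cl2, 0 °C), should give the 8α,17-epoxide F6.
- LiAlH4 in THF opens the epoxide at C17 and reduces both esters to the triol 11, and the route goes on with step 8.

Step 3. Oxidation may also take place at the allylic positions of the two internal alkenes, the alcohol may be carried on to the enal, and conversion may stay low. The fallback sets out from 5 and comes back at 6.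
- Terminal-selective bromohydrin formation (NBS, THF/H2O, 0 °C) gives the bromohydrin F7, and ring closure with K2CO3 in EtOH the 12,13-epoxide F8.
- Cleavage with HIO4 in THF/H2O gives the trisnor aldehyde F9.
- Wittig olefination with 2-(triphenylphosphoranylidene)propanal (toluene, 90 °C) gives the (E)-enal F10.
- 1,2-Reduction with NaBH4 and CeCl3·7H2O in EtOH at 0 °C gives 6.

Step 8. Acylation of the hindered tertiary C8 hydroxyl may stay incomplete or give way to elimination under the acid chloride conditions, and the later methanolysis may not discriminate cleanly. The fallback sets out from 11 and comes back at 13, so that step 9 is no longer needed.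
- Silylation of the two primary hydroxyls (TBSCl, imidazole, DMF) gives the bis(silyl ether) F11.
- Deprotonation of the tertiary alcohol with n-BuLi in THF at −78 °C gives the lithium alkoxide F12, and quenching with acetyl chloride the tertiary acetate F13.
- Removal of both silyl groups with HF·pyridine in THF at 0 °C gives 13.

**Further compounds**

F1 | step 6 | ethyl (4E,8E)-11-[(2S,3S)-3-(hydroxymethyl)-3-methyloxiran-2-yl]-5,9-dimethylundeca-4,8-dienoate | OC[C@]1(C)O[C@H]1CC/C(C)=C/CC/C(C)=C/CCC(=O)OCC
F2 | step 6 | ethyl (4E,8E)-11-[(2S,3S)-3-(acetoxymethyl)-3-methyloxiran-2-yl]-5,9-dimethylundeca-4,8-dienoate | CC(=O)OC[C@]1(C)O[C@H]1CC/C(C)=C/CC/C(C)=C/CCC(=O)OCC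
F3 | step 6 | ethyl 18-acetoxy-3β-hydroxy-14,15,16-trinorlabd-8(17)-en-13-oate | C=C1CC[C@@H]2[C@](C)(CC[C@H](O)[C@@]2(C)COC(C)=O)[C@H]1CCC(=O)OCC
F4 | step 6 | ethyl 18-acetoxy-3β-(phenoxythiocarbonyloxy)-14,15,16-trinorlabd-8(17)-en-13-oate | C=C1CC[C@@H]2[C@](C)(CC[C@H](OC(=S)Oc3ccccc3)[C@@]2(C)COC(C)=O)[C@H]1CCC(=O)OCC
F5 | step 6 | ethyl 18-acetoxy-14,15,16-trinorlabd-8(17)-en-13-oate | C=C1CC[C@@H]2[C@](C)(CCC[C@@]2(C)COC(C)=O)[C@H]1CCC(=O)OCC
F6 | step 6 | ethyl 18-acetoxy-8α,17-epoxy-14,15,16-trinorlabdan-13-oate | C1O[C@@]12CC[C@@H]3[C@](C)(CCC[C@@]3(C)COC(C)=O)[C@H]2CCC(=O)OCC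
F7 | step 3 | ethyl (4E,8E)-12-bromo-13-hydroxy-5,9,13-trimethyltetradeca-4,8-dienoate (racemic) | CC(C)(O)C(Br)CC/C(C)=C/CC/C(C)=C/CCC(=O)OCC
F8 | step 3 | ethyl (4E,8E)-11-(3,3-dimethyloxiran-2-yl)-5,9-dimethylundeca-4,8-dienoate (racemic) | CC1(C)OC1CC/C(C)=C/CC/C(C)=C/CCC(=O)OCC
F9 | step 3 | ethyl (4E,8E)-5,9-dimethyl-12-oxododeca-4,8-dienoate | O=CCC/C(C)=C/CC/C(C)=C/CCC(=O)OCC
F10 | step 3 | ethyl (4E,8E,12E)-5,9,13-trimethyl-14-oxotetradeca-4,8,12-trienoate | O=C/C(C)=C/CC/C(C)=C/CC/C(C)=C/CCC(=O)OCC
F11 | step 8 | 13,18-bis(tert-butyldimethylsilyloxy)-14,15,16-trinorlabdan-8α-ol | O[C@]1(C)CC[C@@H]2[C@](C)(CCC[C@@]2(C)CO[Si](C)(C)C(C)(C)C)[C@H]1CCCO[Si](C)(C)C(C)(C)C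
F12 | step 8 | lithium 13,18-bis(tert-butyldimethylsilyloxy)-14,15,16-trinorlabdan-8α-olate | [Li+].[O-][C@]1(C)CC[C@@H]2[C@](C)(CCC[C@@]2(C)CO[Si](C)(C)C(C)(C)C)[C@H]1CCCO[Si](C)(C)C(C)(C)C
F13 | step 8 | 8α-acetoxy-13,18-bis(tert-butyldimethylsilyloxy)-14,15,16-trinorlabdane | CC(=O)O[C@]1(C)CC[C@@H]2[C@](C)(CCC[C@@]2(C)CO[Si](C)(C)C(C)(C)C)[C@H]1CCCO[Si](C)(C)C(C)(C)C
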